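The runs are simulated for an exercise; noise was put on by code.

A ratio of 3.78 starts the dispute: that is how much the gap between L and its last north-west reading, 80.8 %, shrinks from 2.50 h to 6.00 h.

| setting | north-west | flask |
|---|---|---|
| Q | 3 M | 3.0 M |
| X | 200 mM (held) | 200 mM (held) |
| remark | the very flask that is asked about, followed so far |  |
| time |  | 2.5 d |

north-west run (percent of the Q charged)

| time / h | L / % | Q / % |
|---|---|---|
| 2.50 | 89.5 | 0 |
| 6.00 | 83.1 | 3.0 |
| 12.0 | 82.4 | 0.1 |
| 20.0 | 80.8 | 2.0 |

(readings scatter by 1 percentage point)

- at the start none of X is in solution

- Saturday's: doubling the transfer coefficient of X, all else as stated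
- Friday's: doubling the saturation concentration of X, all else as stated

- L at 2.5 d, in percent of the Q charged
- the change that raises the amount of L at 2.5 d, in percent of the Q charged most ("none" if none brings more than 2 percentage points) (Saturday's / Friday's / none)
- amount of L at 2.5 d, in percent of the Q charged, after Saturday's

Ben sees a slow straight line. From 6.00 h to 20.0 h L loses 2.3 percentage points, and that pace carried on to the asked time gives 74.2 %.

Ana sees a gap closing and counts turnovers. The ratio means the gap halves every 1.82 h, a reading of the halving time (the relaxation half-life), and the asked time holds 32.9 such halvings. Ben's loss, she answers, rests on two readings that each scatter by 1 point.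

I side with Ana. The asked time is far longer than the halving time, so I put L at the floor, near 80.8 %. Hastening X by either change acts on the first hours, so I expect no gain of 2 points and the same L after Saturday's.

The forecast leans Ana's way but stands lower, at 79 % (73 % to 82 %), with 78.5 % (71 % to 82 %) after Saturday's and best none, holding that “the loss levels off once X reaches saturation”.

    L ⇌ Z (K = 0.240, k = 0.0665 h⁻¹)
    Q + E → L + D (k = 37.6 M⁻¹ h⁻¹)
    Q ⇌ J (K = 0.941, k = 0.0103 h⁻¹)
    X ⇌ E, rate k4*(csat - [E]) (kL = 16.8 h⁻¹)

The flask gives 80.4 %, and 80.5 % after Saturday's. Saturday's brings 0.097 points and Friday's 0.12 points, both less than 2 points, so the best is none. Ben keeps the stretch he read: the flask's L still goes from 83.2 % at 0.250 d to 80.3 % at 1.25 d, and it stands at 80.4 % at 2.50 d. The same flask read at 25 h holds 13.7 of Ana's halvings, so the count again puts L at the floor, and that flask gives 80.3 %.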